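**Retrosynthetic overview**
1. The target is traced back by cleavage of five methyl ethers and by dehydrogenation to a 2-(4,5-dimethoxycyclohexa-1,4-dienyl)chromone.
2. The strategy rests on ring B (C1'–C6'), which carries adjacent oxygens on C3' and C4' and one carbon substituent on C1'. Cutting C1'–C2' and C5'–C6' gives 2,3-dimethoxybuta-1,3-diene (C2'–C5') and the ethynyl group (C1', C6') of a 2-ethynylchromone, joined forward by a cobalt-catalysed [4+2] cycloaddition.
3. The alkyne comes from the chromone-2-carbaldehyde by one-carbon homologation, and the aldehyde from the chromone-2-carboxylate by reduction and re-oxidation.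
4. Ring C is closed by Claisen condensation of a 3-benzylated 2-hydroxyacetophenone with diethyl oxalate and acid cyclodehydration. The acetophenone comes from Grignard addition to a salicylaldehyde, ionic hydrogenation and a Fries acylation.
5. Ring order: ring A and the anisyl ring are bought, ring C is formed in step 4, ring B is formed in step 8 and made aromatic in step 9.

Key step: step 8

Remark: 2 and 13 are taken as purchased reagents. The only stereocentre on the route (the carbinol carbon of 3) is formed racemic and removed in step 2, and the target has none.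

**Step 1**
Reactants: 1 2-hydroxy-4,6-dimethoxybenzaldehyde; 2 4-methoxyphenylmagnesium bromide
Product: 3 2-[hydroxy(4-methoxyphenyl)methyl]-3,5-dimethoxyphenol (racemic)
Conditions: 2 (3 equiv), THF, 0 °C → rt; then H2O, pH 7 buffer; used crude
Reagents that add atoms: none
Why: The first equivalent of the Grignard reagent deprotonates the phenol and a further one adds to the magnesium-chelated aldehyde (Grignard 1,2-addition), giving the carbinol as a racemate whose stereocentre is erased in step 2.

**Step 2**
Reactants: 3 2-[hydroxy(4-methoxyphenyl)methyl]-3,5-dimethoxyphenol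
Product: 4 3,5-dimethoxy-2-(4-methoxybenzyl)phenol
Conditions: Et3SiH (3 equiv), CF3CO2H, CH2Cl2, −20 → 0 °C
Reagents that add atoms: none
Why: This is an ionic hydrogenation in which CF3CO2H ionises the doubly benzylic carbinol to a diarylmethyl cation stabilised by three oxygen donors and Et3SiH delivers hydride to it, excess silane and low temperature keeping Friedel–Crafts self-alkylation behind.

**Step 3**
Reactants: 4 3,5-dimethoxy-2-(4-methoxybenzyl)phenol
Product: 6 1-[2-hydroxy-4,6-dimethoxy-3-(4-methoxybenzyl)phenyl]ethanone, via aryl acetate 5 (not isolated)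
Conditions: Ac2O (1.5 equiv), BF3·OEt2 (3 equiv), 60 °C; then H2O, 50 °C
Reagents that add atoms: acetic anhydride, CC(=O)OC(C)=O
Why: O-Acetylation followed by BF3-promoted Fries rearrangement (Friedel–Crafts C-acylation) should place the acetyl group on the only free position ortho to the phenol, where the boron-chelated ketone is favoured over the position flanked by two methoxy groups, and BF3 does not cleave aryl methyl ethers.

**Step 4**
Reactants: 6 1-[2-hydroxy-4,6-dimethoxy-3-(4-methoxybenzyl)phenyl]ethanone; 7 diethyl oxalate
Product: 9 ethyl 5,7-dimethoxy-8-(4-methoxybenzyl)-4-oxo-4H-chromene-2-carboxylate, via diketo ester 8 (not isolated)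
Conditions: 7 (3 equiv), NaOEt (4 equiv), EtOH, reflux; then HCl, EtOH, 70 °C
Reagents that add atoms: none
Why: Crossed Claisen condensation of the methyl ketone enolate with the non-enolisable oxalate gives the diketo ester, and acid-catalysed attack of the phenol on the C2 ketone with loss of water (6-exo-trig addition–elimination, the classical chromone-2-carboxylate synthesis) closes ring C.

**Step 5**
Reactants: 9 ethyl 5,7-dimethoxy-8-(4-methoxybenzyl)-4-oxo-4H-chromene-2-carboxylate
Product: 10 2-(hydroxymethyl)-5,7-dimethoxy-8-(4-methoxybenzyl)-4H-chromen-4-one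
Conditions: NaBH4 (1.5 equiv), EtOH/THF, 0 °C
Reagents that add atoms: none
Why: This is a chemoselective borohydride reduction, since the ester on the electron-poor C2 of the pyrone behaves like an activated heteroaryl ester whereas the C4 carbonyl is a vinylogous ester further deactivated by the 5- and 7-methoxy groups, as is known for chromone-2-carboxylates.

**Step 6**
Reactants: 10 2-(hydroxymethyl)-5,7-dimethoxy-8-(4-methoxybenzyl)-4H-chromen-4-one
Product: 11 5,7-dimethoxy-8-(4-methoxybenzyl)-4-oxo-4H-chromene-2-carbaldehyde
Conditions: Dess–Martin periodinane (1.2 equiv), CH2Cl2, rt; used directly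
Reagents that add atoms: none
Why: Dess–Martin oxidation should convert the primary, allylic-type alcohol to the aldehyde under neutral, non-aqueous conditions without over-oxidation and without touching the diarylmethane CH2 or the methyl ethers.

**Step 7**
Reactants: 11 5,7-dimethoxy-8-(4-methoxybenzyl)-4-oxo-4H-chromene-2-carbaldehyde
Product: 12 2-ethynyl-5,7-dimethoxy-8-(4-methoxybenzyl)-4H-chromen-4-one
Conditions: dimethyl (1-diazo-2-oxopropyl)phosphonate (1.3 equiv), K2CO3 (2 equiv), MeOH/THF, 0 °C → rt
Reagents that add atoms: dimethyl (1-diazo-2-oxopropyl)phosphonate, CC(=O)C(=[N+]=[N-])P(=O)(OC)OC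
Why: In this Ohira–Bestmann (Seyferth–Gilbert) homologation the diazomethylphosphonate anion adds to the aldehyde in Horner–Wadsworth–Emmons fashion and the diazoalkene loses N2 with a 1,2-hydrogen shift to the terminal alkyne, while K2CO3 at 0 °C should be mild enough to leave the 5,7-dimethoxychromone ring closed.

**Step 8**
Reactants: 12 2-ethynyl-5,7-dimethoxy-8-(4-methoxybenzyl)-4H-chromen-4-one; 13 2,3-dimethoxybuta-1,3-diene
Product: 14 2-(4,5-dimethoxycyclohexa-1,4-dien-1-yl)-5,7-dimethoxy-8-(4-methoxybenzyl)-4H-chromen-4-one
Conditions: 13 (3 equiv), CoBr2(dppe) (10 mol%, dppe = 1,2-bis(diphenylphosphino)ethane), Zn powder (20 mol%), ZnI2 (20 mol%), CH2Cl2, rt; filtration through basic Al2O3, used directly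
Reagents that add atoms: none
Why: Proposed new method: zinc reduces the divalent cobalt of CoBr2(dppe) to monovalent cobalt and ZnI2 abstracts halide, giving a cationic cobalt–dppe centre that binds diene 13 in its s-cis form together with the ethynyl group of 12, couples them oxidatively and releases the ring by reductive elimination, so that C1'–C2' and C5'–C6' are formed and ring B closes in a formal [4+2] mode as a non-conjugated 1,4-cyclohexadiene. The closest known reaction type is the cobalt-catalysed neutral Diels–Alder reaction of terminal aryl alkynes with 2,3-dimethylbutadiene and with 2-silyloxybutadienes, which gives 1,4-cyclohexadienes that are dehydrogenated to arenes; what is new is the pairing of a 2,3-dialkoxy diene with an alkyne carried on C2 of a chromone. The catalysed mode is preferred to simple heating because the alkyne is only a vinylogous ynone whose acceptor is damped by the ring oxygen and the 5- and 7-methoxy groups, so that an uncatalysed normal-demand cycloaddition would need temperatures at which the bis(enol ether) diene polymerises. No stereocentre is created and, the diene being symmetric, no regiochemical question arises, so the two methoxy groups must end on C3' and C4'. The selectivity needed is chemoselectivity for the terminal alkyne over the trisubstituted endocyclic C2=C3 bond and over alkyne cyclotrimerisation; the first follows from the catalyst's preference for an unhindered alkyne over a hindered alkene, the second from the excess of diene and the bisphosphine ligand.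

**Step 9**
Reactants: 14 2-(4,5-dimethoxycyclohexa-1,4-dien-1-yl)-5,7-dimethoxy-8-(4-methoxybenzyl)-4H-chromen-4-one
Product: 15 2-(3,4-dimethoxyphenyl)-5,7-dimethoxy-8-(4-methoxybenzyl)-4H-chromen-4-one
Conditions: DDQ (1.05 equiv), toluene, 0 °C → rt
Reagents that add atoms: none
Why: DDQ abstracts hydride from a doubly allylic CH2 of the 1,4-cyclohexadiene and the cation loses a proton (dehydrogenative aromatisation), a process driven by the gain of aromaticity and far faster than oxidation of the diarylmethane CH2 when one equivalent is used at low temperature.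

**Step 10**
Reactants: 15 2-(3,4-dimethoxyphenyl)-5,7-dimethoxy-8-(4-methoxybenzyl)-4H-chromen-4-one
Product: 16 8-(4-hydroxybenzyl)luteolin
Conditions: BBr3 (10 equiv), CH2Cl2, −78 °C → rt, prolonged; then H2O
Reagents that add atoms: none
Why: In this Lewis-acid ether cleavage BBr3 coordinates each aryl methyl ether oxygen, bromide removes the methyl group by SN2 and water hydrolyses the aryl borates, the 5-OMe being helped by chelation to the C4 carbonyl and the slower 7-OMe being taken by excess reagent at ambient temperature, which avoids the hot protic acid that could cause Wessely–Moser isomerisation or benzyl migration.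

**Compound list**
1 | 2-hydroxy-4,6-dimethoxybenzaldehyde | O=Cc1c(O)cc(OC)cc1OC | starting material
2 | 4-methoxyphenylmagnesium bromide (THF solution) | COc1ccc([Mg]Br)cc1 | starting material
3 | 2-[hydroxy(4-methoxyphenyl)methyl]-3,5-dimethoxyphenol (racemic) | COc1ccc(C(O)c2c(O)cc(OC)cc2OC)cc1 | intermediate
4 | 3,5-dimethoxy-2-(4-methoxybenzyl)phenol | COc1ccc(Cc2c(O)cc(OC)cc2OC)cc1 | intermediate
5 | 3,5-dimethoxy-2-(4-methoxybenzyl)phenyl acetate (formed in the flask, not isolated) | CC(=O)Oc1cc(OC)cc(OC)c1Cc1ccc(OC)cc1 | intermediate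
6 | 1-[2-hydroxy-4,6-dimethoxy-3-(4-methoxybenzyl)phenyl]ethanone | CC(=O)c1c(O)c(Cc2ccc(OC)cc2)c(OC)cc1OC | intermediate
7 | diethyl oxalate | CCOC(=O)C(=O)OCC | starting material
8 | ethyl 4-[2-hydroxy-4,6-dimethoxy-3-(4-methoxybenzyl)phenyl]-2,4-dioxobutanoate (formed in the flask, not isolated) | CCOC(=O)C(=O)CC(=O)c1c(O)c(Cc2ccc(OC)cc2)c(OC)cc1OC | intermediate
9 | ethyl 5,7-dimethoxy-8-(4-methoxybenzyl)-4-oxo-4H-chromene-2-carboxylate | CCOC(=O)c1cc(=O)c2c(OC)cc(OC)c(Cc3ccc(OC)cc3)c2o1 | intermediate
10 | 2-(hydroxymethyl)-5,7-dimethoxy-8-(4-methoxybenzyl)-4H-chromen-4-one | OCc1cc(=O)c2c(OC)cc(OC)c(Cc3ccc(OC)cc3)c2o1 | intermediate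
11 | 5,7-dimethoxy-8-(4-methoxybenzyl)-4-oxo-4H-chromene-2-carbaldehyde | O=Cc1cc(=O)c2c(OC)cc(OC)c(Cc3ccc(OC)cc3)c2o1 | intermediate
12 | 2-ethynyl-5,7-dimethoxy-8-(4-methoxybenzyl)-4H-chromen-4-one | C#Cc1cc(=O)c2c(OC)cc(OC)c(Cc3ccc(OC)cc3)c2o1 | intermediate
13 | 2,3-dimethoxybuta-1,3-diene | COC(=C)C(=C)OC | starting material
14 | 2-(4,5-dimethoxycyclohexa-1,4-dien-1-yl)-5,7-dimethoxy-8-(4-methoxybenzyl)-4H-chromen-4-one | O=c1cc(C2=CCC(OC)=C(OC)C2)oc2c(Cc3ccc(OC)cc3)c(OC)cc(OC)c12 | intermediate
15 | 2-(3,4-dimethoxyphenyl)-5,7-dimethoxy-8-(4-methoxybenzyl)-4H-chromen-4-one | O=c1cc(-c2ccc(OC)c(OC)c2)oc2c(Cc3ccc(OC)cc3)c(OC)cc(OC)c12 | intermediate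
16 | 8-(4-hydroxybenzyl)luteolin, 2-(3,4-dihydroxyphenyl)-5,7-dihydroxy-8-(4-hydroxybenzyl)-4H-chromen-4-one | O=c1cc(-c2ccc(O)c(O)c2)oc2c(Cc3ccc(O)cc3)c(O)cc(O)c12 | target

**Step count**
Total steps: 10. Longest linear sequence: 10 steps (compound 1 to compound 16).

**Steps most likely to fail**

Step 8 (cobalt-catalysed ring B cycloaddition). The catalyst may be tied up by chelation at the C4 carbonyl and 5-methoxy pair. The alkyne may cyclotrimerise instead of cross-adding. ZnI2 may also isomerise the bis(enol ether) ring with loss of methanol before dehydrogenation. The fallback sets out from compound 6 and comes back to the route at compound 15, so that steps 4 to 9 are not needed. Compound 6 is O-acylated with 3,4-dimethoxybenzoyl chloride (pyridine, DMAP) to 2-acetyl-3,5-dimethoxy-6-(4-methoxybenzyl)phenyl 3,4-dimethoxybenzoate F1. Baker–Venkataraman rearrangement (KOH, pyridine, 50 °C) moves the aroyl group to carbon and gives 1-(3,4-dimethoxyphenyl)-3-[2-hydroxy-4,6-dimethoxy-3-(4-methoxybenzyl)phenyl]propane-1,3-dione F2. Acid cyclodehydration (AcOH, catalytic H2SO4, 90 °C) then gives 15.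

Step 7 (Ohira–Bestmann homologation). Methoxide may open the pyrone ring by attack at C2, or methanol may add in conjugate fashion to the newly formed ene-yne-one. The fallback sets out from compound 11 and comes back at compound 12. Wittig reaction of 11 with the ylide from (chloromethyl)triphenylphosphonium chloride and NaN(SiMe3)2 (THF, −78 °C → rt) gives 2-(2-chlorovinyl)-5,7-dimethoxy-8-(4-methoxybenzyl)-4H-chromen-4-one F3 as an E/Z mixture. Dehydrochlorination with LiN(iPr)2 (THF, −78 °C) and protonation of the lithium acetylide then give 12, with no methoxide or methanol present at any stage.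

Step 3 (acetylation and Fries rearrangement). The Lewis acid may promote migration or loss of the 4-methoxybenzyl group by retro-Friedel–Crafts cleavage, or acylation may go para to the phenol. The fallback sets out from compound 4 and comes back at compound 6. Magnesium-mediated ortho-formylation (MgCl2, Et3N, paraformaldehyde, MeCN, reflux) gives 2-hydroxy-4,6-dimethoxy-3-(4-methoxybenzyl)benzaldehyde F4. Addition of MeMgBr (THF, 0 °C) gives racemic 2-(1-hydroxyethyl)-3,5-dimethoxy-6-(4-methoxybenzyl)phenol F5. Oxidation of the benzylic alcohol with activated MnO2 (CH2Cl2, rt) gives 6, and no strong acid meets the diarylmethane.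

**Further compounds**
F1 | step 8 | 2-acetyl-3,5-dimethoxy-6-(4-methoxybenzyl)phenyl 3,4-dimethoxybenzoate | CC(=O)c1c(OC(=O)c2ccc(OC)c(OC)c2)c(Cc2ccc(OC)cc2)c(OC)cc1OC
F2 | step 8 | 1-(3,4-dimethoxyphenyl)-3-[2-hydroxy-4,6-dimethoxy-3-(4-methoxybenzyl)phenyl]propane-1,3-dione | O=C(CC(=O)c1ccc(OC)c(OC)c1)c1c(O)c(Cc2ccc(OC)cc2)c(OC)cc1OC
F3 | step 7 | 2-(2-chlorovinyl)-5,7-dimethoxy-8-(4-methoxybenzyl)-4H-chromen-4-one (E/Z mixture) | ClC=Cc1cc(=O)c2c(OC)cc(OC)c(Cc3ccc(OC)cc3)c2o1
F4 | step 3 | 2-hydroxy-4,6-dimethoxy-3-(4-methoxybenzyl)benzaldehyde | O=Cc1c(O)c(Cc2ccc(OC)cc2)c(OC)cc1OC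
F5 | step 3 | 2-(1-hydroxyethyl)-3,5-dimethoxy-6-(4-methoxybenzyl)phenol (racemic) | CC(O)c1c(O)c(Cc2ccc(OC)cc2)c(OC)cc1OC
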